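**Strategy.** The route rests on cutting both C–C bonds at the exocyclic carbinol carbon, the CH that links oxolane C3, C1 of one syringyl ring and the hydroxyl oxygen. That carbon is brought in from dichloromethane: a chiral-diol boronic ester on oxolane C3 takes up LiCHCl2 and then an aryl Grignard reagent, so that two boron-to-carbon 1,2-shifts join ring, one-carbon unit and arene and fix the carbinol configuration under reagent control. The precursor is the trans-4-(4-benzyloxy-3,5-dimethoxybenzyl)oxolan-3-yl boronate of (S,S)-1,2-dicyclohexylethane-1,2-diol, obtained by asymmetric hydroboration of a 3-benzyl-2,5-dihydrofuran; oxidation at boron and debenzylation finish the synthesis.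

Key step: step 7

**Remarks on the chemistry (made before the steps)**
- Numbering used: oxolane O1; C3 carries boron and later the exocyclic carbon Cα; C4 carries the arylmethyl group.
- The target is read as (αS,3R,4R) with the C3 and C4 substituents trans.
- Sense of induction: (R,R)-1,2-diols of this family give (αS)-chloro boronates, so the (S,S)-diol gives the (αR)-chloride. Aryl transfer with inversion then gives the (αS)-boronate, and oxidation with retention gives the (S)-carbinol.
- Assumption: IpcBH2 is used as a titrated ethereal stock solution made beforehand from its TMEDA adduct. Its facial preference on alkene 9 is assumed to parallel that on 1-methylcyclopentene.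
- Grignard reagent 3 is made once, as a titrated THF solution kept under argon, at a scale that serves both step 3 and step 7.
- The chiral diol is installed in the same pot as the hydroboration. Any minor enantiomer of the oxolanyl group thereby becomes a diastereomeric ester, which should be removable before the key step.

**Step 1**
Reactants: 1 4-bromo-2,6-dimethoxyphenol
Product: 2 2-(benzyloxy)-5-bromo-1,3-dimethoxybenzene
Conditions: BnBr, K2CO3, DMF, rt
Reagents that add atoms: benzyl bromide, BrCc1ccccc1
Why: Williamson ether synthesis, in which the phenoxide formed by K2CO3 is benzylated by SN2 displacement; the benzyl ether is chosen because it should survive Grignard formation, alkoxide, hydroboration, organolithium at low temperature and alkaline peroxide.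

**Step 2**
Reactants: 2 2-(benzyloxy)-5-bromo-1,3-dimethoxybenzene
Product: 3 [4-(benzyloxy)-3,5-dimethoxyphenyl]magnesium bromide (titrated THF solution, stored under argon)
Conditions: Mg turnings, THF, 40 °C; titration
Reagents that add atoms: magnesium, [Mg]
Why: Grignard formation by oxidative insertion of magnesium into the aryl C–Br bond, to which the benzyl and methyl aryl ethers are inert; the solution is stable enough in THF under argon to be drawn on in two later steps.

**Step 3**
Reactants: 3 [4-(benzyloxy)-3,5-dimethoxyphenyl]magnesium bromide; 4 3-chloro-2-(chloromethyl)prop-1-ene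
Product: 5 2-(benzyloxy)-5-[2-(chloromethyl)prop-2-en-1-yl]-1,3-dimethoxybenzene
Conditions: 3 added slowly to 4 (3 equiv), Li2CuCl4 (3 mol%), THF, −20 to 0 °C
Reagents that add atoms: none
Why: Copper-catalysed allylic substitution by a Grignard reagent, in which SN2 and SN2' attack on the symmetric bis-allylic dichloride lead to the same product, while excess 4 and inverse addition should keep the second chloride intact.

**Step 4**
Reactants: 5 2-(benzyloxy)-5-[2-(chloromethyl)prop-2-en-1-yl]-1,3-dimethoxybenzene; 6 allyl alcohol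
Product: 8 2-(benzyloxy)-1,3-dimethoxy-5-{2-[(prop-2-en-1-yloxy)methyl]prop-2-en-1-yl}benzene, via sodium prop-2-en-1-olate 7 (not isolated)
Conditions: 6, NaH, THF, 0 °C (gives 7); then 5, n-Bu4NI (cat.), THF, 0 °C to rt
Reagents that add atoms: none
Why: Williamson ether synthesis, in which the alkoxide displaces the reactive primary allylic chloride (direct and allylic-transposed attack again give one product) and the aryl ethers are inert.

**Step 5**
Reactants: 8 2-(benzyloxy)-1,3-dimethoxy-5-{2-[(prop-2-en-1-yloxy)methyl]prop-2-en-1-yl}benzene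
Product: 9 3-[4-(benzyloxy)-3,5-dimethoxybenzyl]-2,5-dihydrofuran
Conditions: second-generation Grubbs catalyst RuCl2(=CHPh)(PCy3)(H2IMes) (2 mol%), CH2Cl2, 40 °C
Reagents that add atoms: none
Why: Ring-closing metathesis of a 1,6-diene, in which the catalyst should load at the monosubstituted allyl terminus and close onto the 1,1-disubstituted alkene to give the five-membered trisubstituted cycloalkene with loss of ethene.

**Step 6**
Reactants: 9 3-[4-(benzyloxy)-3,5-dimethoxybenzyl]-2,5-dihydrofuran; 10 (S,S)-1,2-dicyclohexylethane-1,2-diol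
Product: 13 (4S,5S)-2-{(3R,4R)-4-[4-(benzyloxy)-3,5-dimethoxybenzyl]oxolan-3-yl}-4,5-dicyclohexyl-1,3,2-dioxaborolane, via isopinocampheyl(oxolanyl)borane 11 (not isolated), via diethyl oxolanylboronate 12 (not isolated)
Conditions: IpcBH2 from (+)-α-pinene (1.05 equiv), Et2O, −25 °C; CH3CHO (excess), 0 °C to rt; volatiles off; 10, pentane/Et2O, rt; volatiles off; chromatography or crystallisation
Reagents that add atoms: isopinocampheylborane from (+)-α-pinene (supplies boron), C[C@H]1[C@H](B)C[C@@H]2C[C@H]1C2(C)C
Why: Brown asymmetric hydroboration, in which H and B add syn across the trisubstituted C=C with boron at the unsubstituted carbon, so the ring substituents come out trans, and the isopinocampheyl group selects the alkene face in the sense known for 1-alkylcyclopentenes (this antipode gives (1S,2S)-trans-2-methylcyclopentyl boron compounds, the spatial counterpart of 13); acetaldehyde then expels the terpene as α-pinene and diol 10 displaces ethanol.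

**Step 7**
Reactants: 13 (4S,5S)-2-{(3R,4R)-4-[4-(benzyloxy)-3,5-dimethoxybenzyl]oxolan-3-yl}-4,5-dicyclohexyl-1,3,2-dioxaborolane; 14 dichloromethane; 3 [4-(benzyloxy)-3,5-dimethoxyphenyl]magnesium bromide (THF solution from step 2)
Product: 19 (4S,5S)-2-[(S)-[4-(benzyloxy)-3,5-dimethoxyphenyl]{(3R,4R)-4-[4-(benzyloxy)-3,5-dimethoxybenzyl]oxolan-3-yl}methyl]-4,5-dicyclohexyl-1,3,2-dioxaborolane, via dichloromethyllithium 15 (not isolated), via lithium dichloromethyl borate 16 (not isolated), via alpha-chloro boronate 17 (not isolated), via bromomagnesium aryl borate 18 (not isolated)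
Conditions: 14 (3 equiv), n-BuLi, THF, −100 °C (gives 15); 13, −100 °C; ZnCl2 (THF), −100 °C to rt, 16 h; pentane/aq. NH4Cl wash and solvent switch only, crude 17 in THF; 3 (2 equiv), −78 °C to rt
Reagents that add atoms: none
Why: Dichloromethyllithium adds to the boron of 13 to give borate 16, and ZnCl2 assists loss of one chloride while oxolane C3 migrates from boron to carbon with retention to give the (αR)-chloride 17; Grignard reagent 3 then forms borate 18, from which the aryl group migrates with displacement of chloride and inversion to give the (αS)-boronate 19. The closest known reaction type is the Matteson homologation of chiral-diol boronic esters followed by Grignard substitution of the α-chloro boronic ester. No ring is closed. The one new stereocentre, Cα, is controlled by the C2-symmetric (S,S)-diol on boron and not by the ring, since (R,R)-diols are known to give (αS)-chlorides and the antipode therefore gives (αR). The step needs diastereoselectivity at Cα and preference for the 1,2-shift over ring-opening β-alkoxy elimination of the oxolanyl borate; the diol together with ZnCl2 should secure the first, and the low temperature with chloride scavenging by ZnCl2 the second. C3 and C4 keep their configuration because the migration is stereoretentive.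

**Step 8**
Reactants: 19 (4S,5S)-2-[(S)-[4-(benzyloxy)-3,5-dimethoxyphenyl]{(3R,4R)-4-[4-(benzyloxy)-3,5-dimethoxybenzyl]oxolan-3-yl}methyl]-4,5-dicyclohexyl-1,3,2-dioxaborolane
Product: 20 (S)-[4-(benzyloxy)-3,5-dimethoxyphenyl]{(3R,4R)-4-[4-(benzyloxy)-3,5-dimethoxybenzyl]oxolan-3-yl}methanol
Conditions: 30% H2O2, 2 M NaOH, THF, 0 °C to rt
Reagents that add atoms: hydrogen peroxide, OO
Why: Boronate oxidation, in which hydroperoxide adds to boron and the benzylic carbon migrates from boron to oxygen with retention, so the (S)-carbinol should result and the diol is released for recovery, while the benzyl ethers and the oxolane are inert.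

**Step 9**
Reactants: 20 (S)-[4-(benzyloxy)-3,5-dimethoxyphenyl]{(3R,4R)-4-[4-(benzyloxy)-3,5-dimethoxybenzyl]oxolan-3-yl}methanol
Product: 21 (S)-(4-hydroxy-3,5-dimethoxyphenyl)[(3R,4R)-4-(4-hydroxy-3,5-dimethoxybenzyl)oxolan-3-yl]methanol
Conditions: H2 (1 atm), 10% Pd/C, EtOAc, rt, stopped at full debenzylation
Reagents that add atoms: none
Why: Catalytic hydrogenolysis, in which the two aryl benzyl ethers should be cleaved much faster than the secondary benzylic alcohol in neutral ethyl acetate at ambient pressure, and no stereocentre is touched.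

**Compound list**
1 | 4-bromo-2,6-dimethoxyphenol | COc1cc(Br)cc(OC)c1O | starting material
2 | 2-(benzyloxy)-5-bromo-1,3-dimethoxybenzene | COc1cc(Br)cc(OC)c1OCc1ccccc1 | intermediate
3 | [4-(benzyloxy)-3,5-dimethoxyphenyl]magnesium bromide | COc1cc([Mg]Br)cc(OC)c1OCc1ccccc1 | intermediate (titrated THF solution)
4 | 3-chloro-2-(chloromethyl)prop-1-ene | C=C(CCl)CCl | starting material
5 | 2-(benzyloxy)-5-[2-(chloromethyl)prop-2-en-1-yl]-1,3-dimethoxybenzene | COc1cc(CC(=C)CCl)cc(OC)c1OCc1ccccc1 | intermediate
6 | allyl alcohol (prop-2-en-1-ol) | C=CCO | starting material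
7 | sodium prop-2-en-1-olate | [Na+].[O-]CC=C | intermediate (not isolated)
8 | 2-(benzyloxy)-1,3-dimethoxy-5-{2-[(prop-2-en-1-yloxy)methyl]prop-2-en-1-yl}benzene | COc1cc(CC(=C)COCC=C)cc(OC)c1OCc1ccccc1 | intermediate
9 | 3-[4-(benzyloxy)-3,5-dimethoxybenzyl]-2,5-dihydrofuran | COc1cc(CC2=CCOC2)cc(OC)c1OCc1ccccc1 | intermediate
10 | (S,S)-1,2-dicyclohexylethane-1,2-diol | O[C@@H](C1CCCCC1)[C@@H](O)C1CCCCC1 | starting material
11 | [(1R,2S,3R,5R)-2,6,6-trimethylbicyclo[3.1.1]heptan-3-yl]{(3R,4R)-4-[4-(benzyloxy)-3,5-dimethoxybenzyl]oxolan-3-yl}borane | C[C@H]1[C@H](B[C@H]2COC[C@@H]2Cc2cc(OC)c(OCc3ccccc3)c(OC)c2)C[C@@H]2C[C@H]1C2(C)C | intermediate (not isolated)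
12 | diethyl {(3R,4R)-4-[4-(benzyloxy)-3,5-dimethoxybenzyl]oxolan-3-yl}boronate | COc1cc(C[C@H]2COC[C@@H]2B(OCC)OCC)cc(OC)c1OCc1ccccc1 | intermediate (not isolated)
13 | (4S,5S)-2-{(3R,4R)-4-[4-(benzyloxy)-3,5-dimethoxybenzyl]oxolan-3-yl}-4,5-dicyclohexyl-1,3,2-dioxaborolane | COc1cc(C[C@H]2COC[C@@H]2B2O[C@@H](C3CCCCC3)[C@H](C3CCCCC3)O2)cc(OC)c1OCc1ccccc1 | intermediate (precursor of the key step)
14 | dichloromethane | ClCCl | starting material
15 | dichloromethyllithium | [Li]C(Cl)Cl | intermediate (not isolated)
16 | lithium (dichloromethyl)borate of 13 | [Li+].COc1cc(C[C@H]2COC[C@@H]2[B-]2(C(Cl)Cl)O[C@@H](C3CCCCC3)[C@H](C3CCCCC3)O2)cc(OC)c1OCc1ccccc1 | intermediate (not isolated)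
17 | (4S,5S)-2-[(R)-chloro{(3R,4R)-4-[4-(benzyloxy)-3,5-dimethoxybenzyl]oxolan-3-yl}methyl]-4,5-dicyclohexyl-1,3,2-dioxaborolane | COc1cc(C[C@H]2COC[C@@H]2[C@H](Cl)B2O[C@@H](C3CCCCC3)[C@H](C3CCCCC3)O2)cc(OC)c1OCc1ccccc1 | intermediate (not isolated)
18 | bromomagnesium aryl borate of 17 (B-[4-(benzyloxy)-3,5-dimethoxyphenyl] ate complex) | Br[Mg+].COc1cc(C[C@H]2COC[C@@H]2[C@H](Cl)[B-]2(c3cc(OC)c(OCc4ccccc4)c(OC)c3)O[C@@H](C3CCCCC3)[C@H](C3CCCCC3)O2)cc(OC)c1OCc1ccccc1 | intermediate (not isolated)
19 | (4S,5S)-2-[(S)-[4-(benzyloxy)-3,5-dimethoxyphenyl]{(3R,4R)-4-[4-(benzyloxy)-3,5-dimethoxybenzyl]oxolan-3-yl}methyl]-4,5-dicyclohexyl-1,3,2-dioxaborolane | COc1cc(C[C@H]2COC[C@@H]2[C@H](B2O[C@@H](C3CCCCC3)[C@H](C3CCCCC3)O2)c2cc(OC)c(OCc3ccccc3)c(OC)c2)cc(OC)c1OCc1ccccc1 | intermediate (product of the key step)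
20 | (S)-[4-(benzyloxy)-3,5-dimethoxyphenyl]{(3R,4R)-4-[4-(benzyloxy)-3,5-dimethoxybenzyl]oxolan-3-yl}methanol | COc1cc(C[C@H]2COC[C@@H]2[C@H](O)c2cc(OC)c(OCc3ccccc3)c(OC)c2)cc(OC)c1OCc1ccccc1 | intermediate
21 | (S)-(4-hydroxy-3,5-dimethoxyphenyl)[(3R,4R)-4-(4-hydroxy-3,5-dimethoxybenzyl)oxolan-3-yl]methanol | COc1cc(C[C@H]2COC[C@@H]2[C@H](O)c2cc(OC)c(O)c(OC)c2)cc(OC)c1O | target

**Total step count:** 9. **Longest linear sequence:** 9 steps (1 → 2 → 3 → 5 → 8 → 9 → 13 → 19 → 20 → 21; a second portion of the solution of 3 enters at step 7).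

**Steps most likely to fail**

1. Step 7. The hindered secondary oxolanyl group may form the borate or migrate only sluggishly, borate 16 may open the ring by β-alkoxy elimination, chloride may epimerise 17, or the aryl transfer may be slow. The fallback keeps the first carbenoid insertion and replaces the aryl 1,2-shift by carbonyl chemistry. It sets out from chloride 17 (made from 13 as in step 7). Buffered alkaline H2O2 should convert 17 into (3R,4R)-4-[4-(benzyloxy)-3,5-dimethoxybenzyl]oxolane-3-carbaldehyde F1. Addition of Grignard reagent 3 should give [4-(benzyloxy)-3,5-dimethoxyphenyl]{(3R,4R)-4-[4-(benzyloxy)-3,5-dimethoxybenzyl]oxolan-3-yl}methanol as a mixture of carbinol epimers F2. Dess–Martin periodinane should give [4-(benzyloxy)-3,5-dimethoxyphenyl]{(3R,4R)-4-[4-(benzyloxy)-3,5-dimethoxybenzyl]oxolan-3-yl}methanone F3. CBS reduction with BH3·SMe2 and (R)-2-methyl-CBS-oxazaborolidine, with the aryl group assumed to act as the large substituent, should then return to the route at 20.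

2. Step 6. Facial discrimination by IpcBH2 may be insufficient on this 1-alkylcyclopentene-type alkene, the β-alkoxy organoborane may open the ring, or removal of the terpene group may be incomplete. The fallback replaces asymmetric induction by resolution and sets out from 9. Uncatalysed hydroboration with catecholborane (neat, 70–100 °C) should give racemic trans-2-{4-[4-(benzyloxy)-3,5-dimethoxybenzyl]oxolan-3-yl}-1,3,2-benzodioxaborole F4. Exchange with diol 10 liberates catechol and should give two diastereomeric esters in equal amounts, 13 and (4S,5S)-2-{(3S,4S)-4-[4-(benzyloxy)-3,5-dimethoxybenzyl]oxolan-3-yl}-4,5-dicyclohexyl-1,3,2-dioxaborolane F5. Separation by chromatography or crystallisation returns to the route at 13.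

3. Step 9. Over-reduction may occur, that is hydrogenolytic loss of the benzylic hydroxyl once the para phenol is unmasked. The fallback reverses the order of the last two operations and sets out from 19. Hydrogenolysis (H2, Pd/C, EtOAc) while the benzylic carbon still carries boron should give (4S,5S)-4,5-dicyclohexyl-2-[(S)-(4-hydroxy-3,5-dimethoxyphenyl){(3R,4R)-4-(4-hydroxy-3,5-dimethoxybenzyl)oxolan-3-yl}methyl]-1,3,2-dioxaborolane F6. Oxidation with NaBO3·4H2O in THF/water then arrives directly at 21.

**Further compounds**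
F1 | step 7 | (3R,4R)-4-[4-(benzyloxy)-3,5-dimethoxybenzyl]oxolane-3-carbaldehyde | COc1cc(C[C@H]2COC[C@@H]2C=O)cc(OC)c1OCc1ccccc1
F2 | step 7 | [4-(benzyloxy)-3,5-dimethoxyphenyl]{(3R,4R)-4-[4-(benzyloxy)-3,5-dimethoxybenzyl]oxolan-3-yl}methanol, mixture of carbinol epimers | COc1cc(C[C@H]2COC[C@@H]2C(O)c2cc(OC)c(OCc3ccccc3)c(OC)c2)cc(OC)c1OCc1ccccc1
F3 | step 7 | [4-(benzyloxy)-3,5-dimethoxyphenyl]{(3R,4R)-4-[4-(benzyloxy)-3,5-dimethoxybenzyl]oxolan-3-yl}methanone | COc1cc(C[C@H]2COC[C@@H]2C(=O)c2cc(OC)c(OCc3ccccc3)c(OC)c2)cc(OC)c1OCc1ccccc1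
F4 | step 6 | rac-trans-2-{4-[4-(benzyloxy)-3,5-dimethoxybenzyl]oxolan-3-yl}-1,3,2-benzodioxaborole (one enantiomer drawn) | COc1cc(C[C@H]2COC[C@@H]2B2Oc3ccccc3O2)cc(OC)c1OCc1ccccc1
F5 | step 6 | (4S,5S)-2-{(3S,4S)-4-[4-(benzyloxy)-3,5-dimethoxybenzyl]oxolan-3-yl}-4,5-dicyclohexyl-1,3,2-dioxaborolane | COc1cc(C[C@@H]2COC[C@H]2B2O[C@@H](C3CCCCC3)[C@H](C3CCCCC3)O2)cc(OC)c1OCc1ccccc1
F6 | step 9 | (4S,5S)-4,5-dicyclohexyl-2-[(S)-(4-hydroxy-3,5-dimethoxyphenyl){(3R,4R)-4-(4-hydroxy-3,5-dimethoxybenzyl)oxolan-3-yl}methyl]-1,3,2-dioxaborolane | COc1cc(C[C@H]2COC[C@@H]2[C@H](B2O[C@@H](C3CCCCC3)[C@H](C3CCCCC3)O2)c2cc(OC)c(O)c(OC)c2)cc(OC)c1O
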